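**Retrosynthetic overview**
1. Ketoemblide ⇒ intramolecular hydroboration / B-alkyl Suzuki–Miyaura macrocyclization that forms the C3–C4 bond (the 14-membered carbocycle, closed last) from a terminal-vinyl triene bearing an α-bromo-enoate lactone.
2. That triene ⇒ intermolecular Z-selective Still–Gennari HWE (C12=C13) between a ketone-tethered phosphonate and the Z-dienal (Z-3-isopropylpenta-2,4-dienal); the dienal's C14=C1 geometry comes from a Z-enol triflate/Stille sequence.
3. The phosphonate ketone ⇒ Mukaiyama–Michael of the methyl-ketone silyl enol ether onto a 2-phosphonoacrylate; the methyl ketone ⇒ Wacker oxidation of the vinyl group of a 7-membered bromo-lactone.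
4. The 7-membered lactone (formed first) ⇒ intramolecular HWE of a linalyl α-bromophosphonoacetate onto the aldehyde obtained by cleaving linalool's prenyl alkene. (S)-Linalool sets C8 directly.

Assumption: commercial (S)-(+)-linalool (≥95% ee) is used, and β-ketoester enol triflation (NaH/Tf2O) gives the Z-triflate (OTf cis to ester); stereocentres formed at phosphonate/epoxide carbons are destroyed later.

---

**Step 1**
Reactants: 1 (S)-linalool; 2 diethylphosphonoacetic acid
Product: 3 (S)-linalyl diethylphosphonoacetate
Conditions: 2, 2,4,6-Cl3C6H2COCl, Et3N, THF, rt; then 1, DMAP, toluene, 40 °C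
Reagents that add atoms: none (the trichlorobenzoyl chloride only activates the acid)
Why: Yamaguchi esterification through the mixed anhydride acylates the tertiary alcohol without touching the stereocentre (C8 retained, S).

**Step 2**
Reactants: 3
Product: 4 linalyl 2-bromo-2-(diethoxyphosphoryl)acetate
Conditions: NaH (1.0 equiv), THF, 0 °C; then NBS (1.0 equiv), 0 °C
Reagents that add atoms: NBS, O=C1CCC(=O)N1Br (Br)
Why: C-bromination of the phosphonoacetate carbanion; the new CHBr stereocentre is an epimeric mixture that is destroyed in the HWE of step 5.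

**Step 3**
Reactants: 4
Product: 5 6,7-epoxide of 4 (epoxide carbon unspecified; mixture)
Conditions: mCPBA (1.0 equiv), NaHCO3, CH2Cl2, 0 °C
Reagents that add atoms: mCPBA, OOC(=O)c1cccc(Cl)c1 (O)
Why: Prilezhaev epoxidation is chemoselective for the electron-rich trisubstituted alkene over the vinyl group, which is deactivated by the allylic acyloxy group; the epoxide stereocentre is removed in step 4.

**Step 4**
Reactants: 5
Product: 6 (S)-aldehyde (C5 aldehyde, C8 acyloxy, C8 vinyl)
Conditions: H5IO6, THF/H2O, 0 °C → rt
Reagents that add atoms: water, O (the second carbonyl oxygen derives from water via the diol); H5IO6, OI(=O)(O)(O)(O)O, is the oxidant and no atoms are retained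
Why: Epoxide hydration and Malaprade-type glycol cleavage release acetone and give the C5 aldehyde; C8 is untouched.

**Step 5**
Reactants: 6
Product: 7 (7S)-3-bromo-7-ethenyl-7-methyl-6,7-dihydrooxepin-2(5H)-one
Conditions: LiCl, DBU, MeCN, 0.003 M (syringe-pump addition), rt
Reagents that add atoms: none
Why: Intramolecular Masamune–Roush HWE closes the 7-membered unsaturated lactone, and the ring forces the C4=C5 alkene cis, putting C18 cis to C6 as in the target; C8 is unchanged.

**Step 6**
Reactants: 7
Product: 8 (7S)-7-acetyl-3-bromo-7-methyl-6,7-dihydrooxepin-2(5H)-one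
Conditions: PdCl2 (10 mol%), CuCl (1 equiv), O2, DMF/H2O 7:1, 30 °C
Reagents that add atoms: water, O (ketone oxygen); O2, O=O, is the terminal oxidant
Why: Tsuji–Wacker oxidation is Markovnikov-selective for a vinyl group on an acyloxy-bearing quaternary carbon and gives the methyl ketone (C9/C10); no stereocentre is touched.

**Step 7**
Reactants: 8
Product: 9 (7S)-3-bromo-7-methyl-7-[1-(trimethylsilyloxy)vinyl]-6,7-dihydrooxepin-2(5H)-one
Conditions: TMSOTf, Et3N, CH2Cl2, 0 °C
Reagents that add atoms: TMSOTf, C[Si](C)(C)OS(=O)(=O)C(F)(F)F (Me3Si)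
Why: Only C10 carries α-H, so enol silylation is regiospecific; this avoids strong-base enolization, which would risk an intramolecular Michael addition onto the lactone.

**Step 8**
Reactants: 10 methyl bis(2,2,2-trifluoroethyl)phosphonoacetate (commercial Still–Gennari reagent)
Product: 11 methyl 2-[bis(2,2,2-trifluoroethoxy)phosphoryl]acrylate
Conditions: (CH2O)n, piperidine (cat.), AcOH (cat.), toluene, Dean–Stark, 100 °C; crude used immediately
Reagents that add atoms: formaldehyde, C=O (adds CH2)
Why: Knoevenagel-type condensation of the active methylene with formaldehyde gives the highly electrophilic 2-phosphonoacrylate; no stereocentre is formed.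

**Step 9**
Reactants: 9; 11 (2 equiv)
Product: 12 methyl 5-[(7S)-3-bromo-7-methyl-2-oxo-2,5,6,7-tetrahydrooxepin-7-yl]-2-[bis(2,2,2-trifluoroethoxy)phosphoryl]-5-oxopentanoate (C12 epimeric mixture)
Conditions: Sc(OTf)3 (5 mol%), CH2Cl2, −78 → 0 °C; then aq. NaHCO3
Reagents that add atoms: none
Why: Proposed new method: the nucleophilic terminal CH2 (C10) of silyl enol ether 9 adds to the very electrophilic CH2 terminus of the 2-phosphonoacrylate (C11), and the silylated phosphonate/ester enolate is hydrolysed on workup; the closest known reaction is the Mukaiyama–Michael addition to alkylidene malonates; the new C12 stereocentre is epimeric and is removed by olefination in step 14, and C8 is untouched.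

**Step 10**
Reactants: 13 ethyl isobutyrylacetate (ethyl 4-methyl-3-oxopentanoate)
Product: 14 ethyl (Z)-4-methyl-3-(triflyloxy)pent-2-enoate
Conditions: NaH, Et2O, 0 °C; then Tf2O, CH2Cl2, −78 → 0 °C
Reagents that add atoms: Tf2O, O=S(=O)(OS(=O)(=O)C(F)(F)F)C(F)(F)F (adds SO2CF3)
Why: O-Triflation of the chelated sodium (Z)-enolate gives the Z-enol triflate with OTf cis to the ester, which fixes the C14=C1 geometry for the next step.

**Step 11**
Reactants: 14; 15 vinyltributylstannane
Product: 16 ethyl (Z)-3-isopropylpenta-2,4-dienoate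
Conditions: Pd(PPh3)4 (5 mol%), LiCl, THF, 65 °C
Reagents that add atoms: none (the vinyl group comes from reactant 15)
Why: Scott–Stille coupling proceeds with retention, so the vinyl group (future C2=C3) ends up cis to the ester (future C13), as required at C14=C1.

**Step 12**
Reactants: 16
Product: 17 (Z)-3-isopropylpenta-2,4-dien-1-ol
Conditions: DIBAL-H (2.2 equiv), CH2Cl2, −78 °C
Reagents that add atoms: none
Why: DIBAL reduces the ester to the primary allylic alcohol; alkene geometry is unchanged.

**Step 13**
Reactants: 17
Product: 18 (Z)-3-isopropylpenta-2,4-dienal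
Conditions: MnO2 (20 equiv), CH2Cl2, rt; used immediately
Reagents that add atoms: none
Why: MnO2 selectively oxidizes the dienyl alcohol to the dienal without isomerizing the Z alkene.

**Step 14**
Reactants: 12; 18
Product: 19 methyl (2Z,4Z)-5-isopropyl-2-{3-oxo-3-[(7S)-3-bromo-7-methyl-2-oxo-2,5,6,7-tetrahydrooxepin-7-yl]propyl}hepta-2,4,6-trienoate
Conditions: 12, KHMDS (1.0 equiv), 18-crown-6, THF, −78 °C; then 18, −78 °C
Reagents that add atoms: none
Why: Still–Gennari HWE with the bis(trifluoroethyl) phosphonate gives kinetically controlled Z-selective olefination, so the ester ends up cis to C14 (C11 trans to C14), matching the target's C12=C13 geometry.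

**Step 15**
Reactants: 19
Product: 20 Ketoemblide
Conditions: (i) 9-BBN-H (1.05 equiv), THF, 0 °C → rt, 1.5 h; (ii) slow addition (8 h) to Pd(dppf)Cl2 (20 mol%), AsPh3, K3PO4, THF/DMF/H2O, 60 °C, 2 mM
Reagents that add atoms: none (9-BBN supplies only H, and boron is lost)
Why: Proposed new method: 9-BBN hydroborates the unhindered terminal vinyl (C2=C3) of the triene to give the primary alkyl-9-BBN (B on C3), and intramolecular B-alkyl Suzuki–Miyaura coupling with the vinyl bromide (C4–Br) closes the 14-membered ring; the closest known reaction is the hydroboration/B-alkyl Suzuki macrocyclization used in polyketide synthesis; the ring C4=C5 and both diene geometries are retained, and no new stereocentre forms.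

---

**Compound list**

| # | Name | SMILES | Role |
|---|---|---|---|
| 1 | (S)-(+)-Linalool | C=C[C@@](C)(O)CCC=C(C)C | starting material |
| 2 | Diethylphosphonoacetic acid | CCOP(=O)(OCC)CC(=O)O | starting material |
| 3 | (S)-Linalyl diethylphosphonoacetate | C=C[C@@](C)(OC(=O)CP(=O)(OCC)OCC)CCC=C(C)C | intermediate |
| 4 | Linalyl 2-bromo-2-(diethoxyphosphoryl)acetate | C=C[C@@](C)(OC(=O)C(Br)P(=O)(OCC)OCC)CCC=C(C)C | intermediate |
| 5 | 6,7-Epoxide of 4 | C=C[C@@](C)(OC(=O)C(Br)P(=O)(OCC)OCC)CCC1OC1(C)C | intermediate |
| 6 | Aldehyde (C5-CHO) | C=C[C@@](C)(OC(=O)C(Br)P(=O)(OCC)OCC)CCC=O | intermediate |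
| 7 | (7S)-3-Bromo-7-ethenyl-7-methyl-6,7-dihydrooxepin-2(5H)-one | C=C[C@]1(C)CCC=C(Br)C(=O)O1 | intermediate |
| 8 | (7S)-7-Acetyl-3-bromo-7-methyl-6,7-dihydrooxepin-2(5H)-one | CC(=O)[C@]1(C)CCC=C(Br)C(=O)O1 | intermediate |
| 9 | TMS enol ether of 8 | C=C(O[Si](C)(C)C)[C@]1(C)CCC=C(Br)C(=O)O1 | intermediate |
| 10 | Methyl bis(2,2,2-trifluoroethyl)phosphonoacetate | COC(=O)CP(=O)(OCC(F)(F)F)OCC(F)(F)F | starting material |
| 11 | Methyl 2-[bis(trifluoroethoxy)phosphoryl]acrylate | COC(=O)C(=C)P(=O)(OCC(F)(F)F)OCC(F)(F)F | intermediate |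
| 12 | Phosphonate ketone (Michael adduct) | O=C(CCC(C(=O)OC)P(=O)(OCC(F)(F)F)OCC(F)(F)F)[C@]1(C)CCC=C(Br)C(=O)O1 | intermediate |
| 13 | Ethyl isobutyrylacetate | CCOC(=O)CC(=O)C(C)C | starting material |
| 14 | Ethyl (Z)-4-methyl-3-(triflyloxy)pent-2-enoate | CCOC(=O)/C=C(\OS(=O)(=O)C(F)(F)F)C(C)C | intermediate |
| 15 | Vinyltributylstannane | C=C[Sn](CCCC)(CCCC)CCCC | starting material |
| 16 | Ethyl (Z)-3-isopropylpenta-2,4-dienoate | CCOC(=O)/C=C(\C=C)C(C)C | intermediate |
| 17 | (Z)-3-Isopropylpenta-2,4-dien-1-ol | OC/C=C(\C=C)C(C)C | intermediate |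
| 18 | (Z)-3-Isopropylpenta-2,4-dienal | O=C/C=C(\C=C)C(C)C | intermediate |
| 19 | (2Z,4Z)-Triene ketolactone (Still–Gennari product) | O=C(CC/C(C(=O)OC)=C/C=C(\C=C)C(C)C)[C@]1(C)CCC=C(Br)C(=O)O1 | intermediate |
| 20 | Ketoemblide | COC(=O)/C1=C\C=C(\C(C)C)CCC2=CCC[C@](C)(OC2=O)C(=O)CC1 | target |

**Totals:** 15 steps in total; the longest linear sequence is 10 steps (1 → 3 → 4 → 5 → 6 → 7 → 8 → 9 → 12 → 19 → 20, i.e. steps 1–7, 9, 14, 15).

**Three steps most likely to fail**
1. **Step 15 (hydroboration/macro-Suzuki).** The risks are ketone reduction or triene over-hydroboration by 9-BBN, competing intramolecular Heck reaction, and macrocyclic strain. Fallback: reverse the order of bond formation. Make the C3–C4 bond intermolecularly (B-alkyl Suzuki of a 9-BBN-derived dienal-acetal partner with the bromolactone), then close the 14-membered ring by intramolecular Still–Gennari HWE between the C12 phosphonate and the C13 aldehyde.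
2. **Step 9 (Mukaiyama–Michael to the phosphonoacrylate).** The acceptor may polymerize or the addition may stall. Fallback: convert 8 to the vinyl ketone (Eschenmoser salt, then MeI/NaHCO3) and add phosphonoacetate 10 by conjugate addition (DBU), which is a different C11–C12 disconnection.
3. **Step 5 (7-membered intramolecular HWE lactonization).** Oligomerization or a slow 7-membered closure could give low yield. Fallback: make the lactone by RCM instead: Wacker oxidation of linalool, acryloylation of the tertiary ketol, Grubbs–Hoveyda II RCM onto the prenyl alkene, then α-bromination (Br2, then Et3N). This gives 8 by a different ring-forming reaction.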